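**Assumption:** the single stereocentre is (R), as read from the given SMILES; 10-bromodecan-1-ol, (R)-epichlorohydrin and 2,4,6-trihydroxybenzoic acid are taken as catalogue items.

**Retrosynthetic overview**
- The target comes from a tetrabenzyl precursor (two aryl benzyl ethers, benzyl ester, primary benzyl ether) by one global hydrogenolysis; the secondary acetate is already in place.
- Key disconnection: the aryl C6–CH2 bond, made by a visible-light nickel/photoredox cross-electrophile coupling of an aryl triflate with a chlorohydrin acetate (primary C–Cl).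
- The aryl triflate comes from 2,4,6-trihydroxybenzoic acid by tribenzylation (the chelated OH is left free) and triflation.
- The chlorohydrin acetate comes from (R)-epichlorohydrin, which supplies the only stereocentre, and the Grignard reagent of benzyl 10-bromodecyl ether, acetylated in the same flask.
- No ring is formed; the benzene ring is bought.

**Route**

Step 1
Reactants: 1 10-bromodecan-1-ol
Product: 2 [(10-bromodecyl)oxy]methylbenzene (benzyl 10-bromodecyl ether)
Conditions: BnOC(=NH)CCl3 (1.3 equiv), TfOH (5 mol%), CH2Cl2/cyclohexane, 0 °C → rt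
Reagents that add atoms: benzyl 2,2,2-trichloroacetimidate, N=C(OCc1ccccc1)C(Cl)(Cl)Cl
Why: Acid-catalysed trichloroacetimidate O-benzylation protects the primary alcohol without base, so the alkyl bromide is untouched.

Step 2
Reactants: 2 benzyl 10-bromodecyl ether; 3 (R)-epichlorohydrin [(2R)-2-(chloromethyl)oxirane]
Product: 6 (2R)-13-(benzyloxy)-1-chlorotridecan-2-yl acetate, via Grignard reagent 4 (not isolated), via bromomagnesium alkoxide 5 (not isolated)
Conditions: Mg, THF, 45 °C; then CuI (10 mol%), 3 (1.2 equiv), −40 → −20 °C; then Ac2O (2.5 equiv), DMAP (5 mol%), −20 °C → rt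
Reagents that add atoms: acetic anhydride, CC(=O)OC(C)=O
Why: Copper-catalysed Grignard opening of the epoxide at its unsubstituted CH2 (SN2; neither the C2–O bond nor the C–Cl bond is touched, so the (R) centre of 3 is carried over unchanged), followed by O-acetylation of the magnesium alkoxide in the same flask.

Step 3
Reactants: 7 2,4,6-trihydroxybenzoic acid
Product: 8 benzyl 2,4-bis(benzyloxy)-6-hydroxybenzoate
Conditions: BnBr (3.0 equiv), K2CO3 (3.0 equiv), DMF, 0 °C → rt
Reagents that add atoms: benzyl bromide, BrCc1ccccc1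
Why: Carboxylate and Williamson O-alkylation with exactly three equivalents benzylates the acid, the para OH and one ortho OH, while the last ortho OH stays free because it is hydrogen-bonded to the ester carbonyl.

Step 4
Reactants: 8 benzyl 2,4-bis(benzyloxy)-6-hydroxybenzoate
Product: 9 benzyl 2,4-bis(benzyloxy)-6-[(trifluoromethanesulfonyl)oxy]benzoate
Conditions: Tf2O (1.3 equiv), pyridine, CH2Cl2, 0 °C
Reagents that add atoms: trifluoromethanesulfonic anhydride, O=S(=O)(OS(=O)(=O)C(F)(F)F)C(F)(F)F
Why: Standard O-triflation of the remaining phenol turns it into a C(sp2) electrophile at exactly the ring position that must carry the side chain.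

Step 5
Reactants: 9 benzyl 2,4-bis(benzyloxy)-6-[(trifluoromethanesulfonyl)oxy]benzoate (1.0 equiv); 6 (2R)-13-(benzyloxy)-1-chlorotridecan-2-yl acetate (1.5 equiv)
Product: 10 benzyl 2-[(2R)-2-(acetyloxy)-13-(benzyloxy)tridecyl]-4,6-bis(benzyloxy)benzoate
Conditions: NiBr2(dme) (10 mol%), 4,4'-di-tert-butyl-2,2'-bipyridine (10 mol%), [Ir(dF(CF3)ppy)2(dtbbpy)]PF6 (1 mol%), (Me3Si)3SiNH(1-adamantyl) (1.6 equiv), Na2CO3 (2 equiv), DMA, 450 nm LEDs, 25 °C, degassed
Reagents that add atoms: none
Why: Proposed new method: a silyl-radical-mediated nickel/photoredox cross-electrophile coupling that pairs an aryl triflate with a chlorohydrin acetate (β-acetoxy primary alkyl chloride), a combination not yet shown; the photoexcited iridium complex oxidises the aminosilane, N–H loss and a 1,2-silyl shift from Si to N give a nucleophilic silyl radical that abstracts Cl from the primary C–Cl bond of 6 (polarity-matched, the β-acetoxy group making that carbon more electrophilic); the primary radical is trapped by the aryl–nickel species formed by oxidative addition of 9 to zerovalent nickel (helped by ortho-ester chelation and bromide from NiBr2), reductive elimination from trivalent nickel forms the aryl–CH2 bond, and the reduced photocatalyst returns monovalent nickel to zerovalent nickel; the radical carbon is not the stereocentre and the 1,2-acetoxy shift is far slower than metal capture, so C2 stays (R), and because the C2 oxygen is acetylated throughout it cannot lactonise onto the ortho ester; closest known reaction type: silyl-radical (halogen-atom-transfer) nickel/photoredox cross-electrophile coupling of aryl halides with unactivated alkyl chlorides.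

Step 6
Reactants: 10 benzyl 2-[(2R)-2-(acetyloxy)-13-(benzyloxy)tridecyl]-4,6-bis(benzyloxy)benzoate
Product: 11 2-[(2R)-2-(acetyloxy)-13-hydroxytridecyl]-4,6-dihydroxybenzoic acid (CNP0361881.1)
Conditions: H2 (1 atm), Pd(OH)2/C (20 wt%), EtOAc/THF, rt
Reagents that add atoms: none
Why: Catalytic hydrogenolysis removes the two aryl benzyl ethers, the benzyl ester and the primary alkyl benzyl ether, while the secondary acetate is inert and the homobenzylic C2–O bond is not cleaved, so (R) is retained.

**Compound list**
1 | 10-bromodecan-1-ol | OCCCCCCCCCCBr | starting material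
2 | [(10-bromodecyl)oxy]methylbenzene (benzyl 10-bromodecyl ether) | BrCCCCCCCCCCOCc1ccccc1 | intermediate
3 | (R)-epichlorohydrin, (2R)-2-(chloromethyl)oxirane | ClC[C@H]1CO1 | starting material
4 | [10-(benzyloxy)decyl]magnesium bromide | Br[Mg]CCCCCCCCCCOCc1ccccc1 | intermediate
5 | bromomagnesium (2R)-13-(benzyloxy)-1-chlorotridecan-2-olate | Br[Mg]O[C@H](CCCCCCCCCCCOCc1ccccc1)CCl | intermediate
6 | (2R)-13-(benzyloxy)-1-chlorotridecan-2-yl acetate | CC(=O)O[C@H](CCCCCCCCCCCOCc1ccccc1)CCl | intermediate
7 | 2,4,6-trihydroxybenzoic acid | OC(=O)c1c(O)cc(O)cc1O | starting material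
8 | benzyl 2,4-bis(benzyloxy)-6-hydroxybenzoate | O=C(OCc1ccccc1)c1c(O)cc(OCc2ccccc2)cc1OCc1ccccc1 | intermediate
9 | benzyl 2,4-bis(benzyloxy)-6-[(trifluoromethanesulfonyl)oxy]benzoate | O=C(OCc1ccccc1)c1c(OS(=O)(=O)C(F)(F)F)cc(OCc2ccccc2)cc1OCc1ccccc1 | intermediate
10 | benzyl 2-[(2R)-2-(acetyloxy)-13-(benzyloxy)tridecyl]-4,6-bis(benzyloxy)benzoate | CC(=O)O[C@H](CCCCCCCCCCCOCc1ccccc1)Cc1cc(OCc2ccccc2)cc(OCc2ccccc2)c1C(=O)OCc1ccccc1 | intermediate
11 | 2-[(2R)-2-(acetyloxy)-13-hydroxytridecyl]-4,6-dihydroxybenzoic acid | CC(=O)O[C@H](CCCCCCCCCCCO)Cc1cc(O)cc(O)c1C(=O)O | target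

**Step count:** 6 steps in total. Longest linear sequence: 4 steps (steps 1, 2, 5, 6; equally steps 3, 4, 5, 6).

**Three steps most likely to fail**

Step 5 (the proposed new coupling). Possible failures are slow oxidative addition of the triflate, simple reduction of either partner, or β-acetoxy elimination at nickel. The fallback uses only known chemistry, sets out from 6 and comes back at 10.
- K2CO3 in MeOH at rt removes the acetate and closes the chlorohydrin to (2R)-2-[11-(benzyloxy)undecyl]oxirane F1.
- The Grignard reagent made from commercial 1,3-bis(benzyloxy)-5-bromobenzene (Mg, THF), [3,5-bis(benzyloxy)phenyl]magnesium bromide F2, opens F1 at its CH2 terminus with CuI catalysis (THF, −30 °C). After NH4Cl work-up this gives (2R)-13-(benzyloxy)-1-[3,5-bis(benzyloxy)phenyl]tridecan-2-ol F3, with the stereocentre untouched.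
- Ac2O/pyridine/DMAP gives (2R)-13-(benzyloxy)-1-[3,5-bis(benzyloxy)phenyl]tridecan-2-yl acetate F4.
- Vilsmeier–Haack formylation (POCl3, DMF, 0 → 50 °C) attacks the ring position ortho to the side chain and para to a benzyloxy group. It passes through {2-[(2R)-2-(acetyloxy)-13-(benzyloxy)tridecyl]-4,6-bis(benzyloxy)phenyl}methylidene(dimethyl)ammonium chloride F5, which is hydrolysed with aqueous NaOAc to 2-[(2R)-2-(acetyloxy)-13-(benzyloxy)tridecyl]-4,6-bis(benzyloxy)benzaldehyde F6.
- Pinnick oxidation (NaClO2, NaH2PO4, 2-methyl-2-butene, t-BuOH/H2O) gives 2-[(2R)-2-(acetyloxy)-13-(benzyloxy)tridecyl]-4,6-bis(benzyloxy)benzoic acid F7.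
- BnBr/KHCO3 in DMF esterifies F7 to 10.

Step 3 (selective tribenzylation). Possible failures are C-benzylation or over-benzylation of the phloroglucinol-type ring and decarboxylation. The fallback sets out from 7 and comes back at 8. The carboxylate alone is alkylated first (KHCO3 1.1 equiv, BnBr 1.05 equiv, DMF, rt) to give benzyl 2,4,6-trihydroxybenzoate F8. A Mitsunobu etherification (BnOH 2.1 equiv, PPh3, DIAD, THF, 0 °C) then O-benzylates the para OH and one ortho OH without phenoxide C-alkylation, leaving the ester-chelated OH free, which is 8.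

Step 6 (global debenzylation). Possible failures are slow cleavage of the primary alkyl benzyl ether, or loss of acetic acid with lactonisation of the free acid on long exposure to the catalyst. The fallback sets out from 10 and comes back at 11. It replaces hydrogenolysis by Lewis-acid debenzylation with a cation scavenger (BCl3, pentamethylbenzene, CH2Cl2, −78 → −40 °C, MeOH quench at −78 °C), which cleaves all four benzyl groups and spares the acetate at low temperature. New compounds on its way: none F0.

**Further compounds**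
F1 | step 5 | (2R)-2-[11-(benzyloxy)undecyl]oxirane | C(OCCCCCCCCCCC[C@@H]1CO1)c1ccccc1
F2 | step 5 | [3,5-bis(benzyloxy)phenyl]magnesium bromide | Br[Mg]c1cc(OCc2ccccc2)cc(OCc2ccccc2)c1
F3 | step 5 | (2R)-13-(benzyloxy)-1-[3,5-bis(benzyloxy)phenyl]tridecan-2-ol | O[C@H](CCCCCCCCCCCOCc1ccccc1)Cc1cc(OCc2ccccc2)cc(OCc2ccccc2)c1
F4 | step 5 | (2R)-13-(benzyloxy)-1-[3,5-bis(benzyloxy)phenyl]tridecan-2-yl acetate | CC(=O)O[C@H](CCCCCCCCCCCOCc1ccccc1)Cc1cc(OCc2ccccc2)cc(OCc2ccccc2)c1
F5 | step 5 | {2-[(2R)-2-(acetyloxy)-13-(benzyloxy)tridecyl]-4,6-bis(benzyloxy)phenyl}methylidene(dimethyl)ammonium chloride | CC(=O)O[C@H](CCCCCCCCCCCOCc1ccccc1)Cc1cc(OCc2ccccc2)cc(OCc2ccccc2)c1C=[N+](C)C.[Cl-]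
F6 | step 5 | 2-[(2R)-2-(acetyloxy)-13-(benzyloxy)tridecyl]-4,6-bis(benzyloxy)benzaldehyde | CC(=O)O[C@H](CCCCCCCCCCCOCc1ccccc1)Cc1cc(OCc2ccccc2)cc(OCc2ccccc2)c1C=O
F7 | step 5 | 2-[(2R)-2-(acetyloxy)-13-(benzyloxy)tridecyl]-4,6-bis(benzyloxy)benzoic acid | CC(=O)O[C@H](CCCCCCCCCCCOCc1ccccc1)Cc1cc(OCc2ccccc2)cc(OCc2ccccc2)c1C(=O)O
F8 | step 3 | benzyl 2,4,6-trihydroxybenzoate | O=C(OCc1ccccc1)c1c(O)cc(O)cc1O
F0 | step 6 | none | none
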